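**Plan**

- Numbering used for every compound: C1 is the quaternary oxirane carbon carrying C7H2OBz, C2 is CH–OBz, C3 is CH–OH, C4=C5 is the alkene, C6 is the oxirane CH.
- Enabling feature: the oxirane oxygen sits on C1/C6 directly beside C4=C5. This is the allylic 1,3-shifted form of an oxygen bridging C1 and C4 across a C5=C6 alkene, the ring pattern of a 7-oxanorbornene.
- Retrosynthesis: cut the O2 benzoate and tie O2/O3 back into a cyclic carbonate; cut oxirane C6–O and rejoin that oxygen to C4 (oxanorbornene); cut C1–C2 and C3–C4 (Diels–Alder) to furfuryl benzoate and vinylene carbonate; cut the C7 ester.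
- Forward: esterification; [4+2] forms the carbocycle, the oxygen bridge and the fused carbonate at once; resolution; the bridge is opened and the oxirane closed in one flask; carbonate removed; O2 benzoylated.
- Stereochemistry: cis O2/O3 and their exo (bridge-side) placement come from the suprafacial cycloaddition. Absolute configuration comes from chiral-phase separation of the exo adduct, reinforced by a matched chiral rhodium catalyst. C6 is set by two inversions relative to the bridge oxygen, which puts the oxirane syn to O2/O3.

Key step: step 4

Assumption: the (R,S) antipode of the ferrocenyl diphosphine is taken as the one matched to 6 for cleavage of the C4–O bond; this rests on a recalled sense of induction for benzo-fused oxabicycles and must be checked in a test run, and if it is the reverse the (S,R) antipode is used with nothing else changed.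

**Step 1**
Reactants: 1 furfuryl alcohol; 2 benzoyl chloride
Product: 3 furfuryl benzoate (furan-2-ylmethyl benzoate)
Conditions: Et3N (1.3 equiv), DMAP (5 mol %), CH2Cl2, 0 °C to rt
Reagents that add atoms: none
Why: DMAP-catalysed O-acylation of a primary alcohol by an acid chloride (nucleophilic acyl substitution), with the amine base keeping HCl away from the acid-sensitive furan; no stereocentre is involved.

**Step 2**
Reactants: 3 furfuryl benzoate; 4 vinylene carbonate
Product: 5 racemic exo cycloadduct, rac-[(1R*,2R*,3R*,4R*)-2,3-(carbonyldioxy)-7-oxabicyclo[2.2.1]hept-5-en-1-yl]methyl benzoate (carbonate oxygens on the side of the oxygen bridge)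
Conditions: neat, 3 in twofold excess, BHT (1 mol %), sealed tube, 125 °C, 48 h; exo isomer separated from the endo isomer on SiO2
Reagents that add atoms: none
Why: Thermal Diels–Alder [4+2] cycloaddition of a 2-substituted furan to a symmetrical cis dienophile, so no regiochemical question arises; the suprafacial addition fixes O2 and O3 cis to each other, and under these reversible conditions the more stable exo carbonate should accumulate (racemic, since neither partner is chiral).

**Step 3**
Reactants: 5 racemic exo cycloadduct
Product: 6 [(1R,2R,3R,4R)-2,3-(carbonyldioxy)-7-oxabicyclo[2.2.1]hept-5-en-1-yl]methyl benzoate (single enantiomer, exo carbonate)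
Conditions: preparative SFC, amylose tris(3,5-dimethylphenylcarbamate) stationary phase, CO2/MeOH, 35 °C
Reagents that add atoms: none
Why: Resolution by chromatography on a polysaccharide chiral phase, which makes or breaks no bond and suits a rigid bicycle with a benzoate chromophore; the (1R,2R,3R,4R) fraction is to be assigned by vibrational circular dichroism against computed spectra.

**Step 4**
Reactants: 6 (1R,2R,3R,4R) exo carbonate of the oxanorbornene
Product: 8 vinyl oxirane carbonate [(1S,2R,3R,6S)-2,3-(carbonyldioxy)-7-oxabicyclo[4.1.0]hept-4-en-1-yl]methyl benzoate, via trans-bromohydrin 7 (not isolated)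
Conditions: [Rh(cod)Cl]2 (2.5 mol %), (R)-1-[(S)-2-(diphenylphosphino)ferrocenyl]ethyldi-tert-butylphosphine (6 mol %), Et3N·HBr (1.5 equiv), THF, 65 °C; then DBU (2.0 equiv), 0 °C to rt
Reagents that add atoms: none
Why: Proposed new method: monovalent rhodium should bind the exo face of C5=C6 together with the bridge oxygen, insert into the secondary C4–O bond and give an allylrhodium alkoxide that bromide (delivered with its proton by Et3N·HBr) attacks at C6 in anti SN2′ fashion, so that trans-bromohydrin 7 with the alkene at C4=C5 is formed; the closest known reaction type is the rhodium-catalysed anti ring opening of oxabicyclic alkenes by alcohols, amines, carboxylates and amine hydrohalides to trans-1,2 products, joined here to a halohydrin-to-epoxide closure. DBU then frees the tertiary C1 alkoxide, which displaces the allylic bromide in a 3-exo-tet SN2 closure and forms the oxirane. The new stereocentre C6 is fixed by two inversions counted from the bridge (bromide anti to the leaving oxygen, alkoxide anti to bromide), so the configuration of C1 in 6 puts the oxirane on the face the bridge held, syn to O2 and O3. The step needs cleavage of C4–O and not of C1–O: the quaternary C1 with its electron-withdrawing CH2OBz resists insertion, and the antipode of the chiral diphosphine is chosen so that catalyst control points to the same bond, as in regiodivergent openings of racemic bridgehead-substituted oxabicycles, which also sends any trace of the wrong enantiomer to a separable regioisomer. It needs attack at C6 and not at C4, on the endo face that only the C2 and C3 hydrogens flank, which the chelated allylrhodium alkoxide favours and which is backed up because bromide interconverts the allylic bromides and only the trans-1,2 isomer can close. Strain release pays for the opening and salt formation for the closure, so the net isomerisation does not rest on an equilibrium between bicycle and oxirane.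

**Step 5**
Reactants: 8 vinyl oxirane carbonate
Product: 9 [(1R,2R,3R,6S)-2,3-dihydroxy-7-oxabicyclo[4.1.0]hept-4-en-1-yl]methyl benzoate (cis diol, both hydroxyls syn to the oxirane)
Conditions: LiOH·H2O (1.05 equiv), THF/H2O (4:1), 0 °C; pH 7 phosphate buffer
Reagents that add atoms: none
Why: Saponification of a strained five-membered cyclic carbonate, which hydroxide should attack far faster than the conjugated, neopentyl-type C7 benzoate, followed by loss of CO2 from the hemicarbonate on buffering; one equivalent of base at 0 °C should spare the benzoate and the oxirane, and no stereocentre is touched.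

**Step 6**
Reactants: 9 cis diol
Product: 11 target, [(1S,2R,3R,6S)-2-(benzoyloxy)-3-hydroxy-7-oxabicyclo[4.1.0]hept-4-en-1-yl]methyl benzoate, via cyclic 2,3-orthobenzoate 10 (not isolated)
Conditions: PhC(OMe)3 (2 equiv), CSA (5 mol %), CH2Cl2, 0 °C to rt; then AcOH/H2O (4:1), 0 °C
Reagents that add atoms: trimethyl orthobenzoate COC(OC)(OC)c1ccccc1; water O
Why: Orthoester-mediated monoacylation of a cis-1,2-diol: mild acid hydrolysis of the orthobenzoate passes through the dioxolanylium ion and the hemiorthoester and should open to the ester on the pseudo-axial oxygen (axial-ester rule), here O2, because the half-chair fixed by the oxirane and the alkene is expected to hold C2–O pseudo-axial, away from the C1–C7 bond, and the allylic C3–O pseudo-equatorial; C2 and C3 keep their configuration since no ring C–O bond is broken.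

**Compound list**

1 | furfuryl alcohol (furan-2-ylmethanol) | OCc1ccco1 | starting material
2 | benzoyl chloride | O=C(Cl)c1ccccc1 | starting material
3 | furfuryl benzoate (furan-2-ylmethyl benzoate) | O=C(OCc1ccco1)c1ccccc1 | intermediate
4 | vinylene carbonate (1,3-dioxol-2-one) | O=C1OC=CO1 | starting material
5 | racemic exo cycloadduct, rac-[(1R*,2R*,3R*,4R*)-2,3-(carbonyldioxy)-7-oxabicyclo[2.2.1]hept-5-en-1-yl]methyl benzoate (both enantiomers written) | O=C(OC[C@]12O[C@H](C=C1)[C@H]3OC(=O)O[C@@H]23)c1ccccc1.O=C(OC[C@@]12O[C@@H](C=C1)[C@@H]3OC(=O)O[C@H]23)c1ccccc1 | intermediate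
6 | [(1R,2R,3R,4R)-2,3-(carbonyldioxy)-7-oxabicyclo[2.2.1]hept-5-en-1-yl]methyl benzoate (exo carbonate) | O=C(OC[C@]12O[C@H](C=C1)[C@H]3OC(=O)O[C@@H]23)c1ccccc1 | intermediate
7 | [(1R,2R,3R,6R)-6-bromo-2,3-(carbonyldioxy)-1-hydroxycyclohex-4-en-1-yl]methyl benzoate (Br trans to the C1 hydroxyl) | O=C(OC[C@]1(O)[C@H](Br)C=C[C@H]2OC(=O)O[C@@H]12)c1ccccc1 | intermediate (not isolated)
8 | [(1S,2R,3R,6S)-2,3-(carbonyldioxy)-7-oxabicyclo[4.1.0]hept-4-en-1-yl]methyl benzoate (oxirane syn to the carbonate) | O=C(OC[C@]12O[C@H]1C=C[C@H]3OC(=O)O[C@@H]23)c1ccccc1 | intermediate
9 | [(1R,2R,3R,6S)-2,3-dihydroxy-7-oxabicyclo[4.1.0]hept-4-en-1-yl]methyl benzoate | O=C(OC[C@]12O[C@H]1C=C[C@@H](O)[C@H]2O)c1ccccc1 | intermediate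
10 | cyclic 2,3-orthobenzoate of 9 (2-methoxy-2-phenyl-1,3-dioxolane fused at C2–C3, either configuration at the orthoester carbon) | O=C(OC[C@]12O[C@H]1C=C[C@H]3OC(OC)(c4ccccc4)O[C@@H]23)c1ccccc1 | intermediate (not isolated)
11 | [(1S,2R,3R,6S)-2-(benzoyloxy)-3-hydroxy-7-oxabicyclo[4.1.0]hept-4-en-1-yl]methyl benzoate | O=C(OC[C@]12O[C@H]1C=C[C@@H](O)[C@H]2OC(=O)c1ccccc1)c1ccccc1 | target

**Count and risks**

Total steps: 6. Longest linear sequence: 6 steps (1 → 3 → 5 → 6 → 8 → 9 → 11).

Step 4. The allylic bromide may not survive until closure: bromide can re-add in SN2′ fashion, rhodium can re-ionise the C–Br bond or the now allylic carbonate, and configuration at C6 can be lost; insertion may also be slow on a bicycle without a fused arene, or fall on C1–O. The fallback separates opening from activation and uses no halide. It sets out from 6, which is opened with water as the oxygen nucleophile under the same rhodium/diphosphine catalyst (a known nucleophile class for this ring opening) to the trans-1,6-diol [(1S,2R,3R,6R)-2,3-(carbonyldioxy)-1,6-dihydroxycyclohex-4-en-1-yl]methyl benzoate F1, which is stable to the catalyst. Mitsunobu cyclodehydration (PPh3, DIAD, THF, 0 °C) then activates the secondary allylic C6 hydroxyl, the tertiary C1 hydroxyl displaces it with inversion, and the sequence comes back to the route at 8. This fallback still relies on the rhodium insertion, so it does not answer a failure of that insertion itself; for wrong-site insertion the first remedy is the other antipode of the ligand.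

Step 6. The hemiorthoester may collapse with poor site selectivity, the benzoyl group may migrate from O2 to O3, or the acid may open the vinyl oxirane. The fallback replaces stereoelectronic control by steric control with a protecting group. It sets out from 9: silylation of the less hindered allylic hydroxyl (TBSCl, imidazole, DMF, −20 °C) should give the 3-O-silyl ether [(1R,2R,3R,6S)-3-(tert-butyldimethylsilyloxy)-2-hydroxy-7-oxabicyclo[4.1.0]hept-4-en-1-yl]methyl benzoate F2. Benzoylation of the remaining C2 hydroxyl (BzCl, DMAP, pyridine, 0 °C to rt) gives the 2-O-benzoate [(1S,2R,3R,6S)-2-(benzoyloxy)-3-(tert-butyldimethylsilyloxy)-7-oxabicyclo[4.1.0]hept-4-en-1-yl]methyl benzoate F3, and desilylation with HF·pyridine buffered with pyridine in THF at 0 °C comes back to the route at 11.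

Step 5. Hydroxide may also saponify the C7 benzoate, the benzoate may migrate to the freed O2, or the oxirane may be opened. The fallback gives up the discrimination between carbonate and benzoate and relies on primary-over-secondary acylation instead. It sets out from 8: methanolysis of both carbonate and benzoate (K2CO3, MeOH, 0 °C) gives the triol (1R,2R,3R,6S)-1-(hydroxymethyl)-7-oxabicyclo[4.1.0]hept-4-ene-2,3-diol F4, and selective benzoylation of the primary hydroxyl (BzCl, 2,4,6-collidine, CH2Cl2, −78 °C) comes back to the route at 9.

**Further compounds**

F1 | step 4 | [(1S,2R,3R,6R)-2,3-(carbonyldioxy)-1,6-dihydroxycyclohex-4-en-1-yl]methyl benzoate | O=C(OC[C@]1(O)[C@H](O)C=C[C@H]2OC(=O)O[C@@H]12)c1ccccc1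
F2 | step 6 | [(1R,2R,3R,6S)-3-(tert-butyldimethylsilyloxy)-2-hydroxy-7-oxabicyclo[4.1.0]hept-4-en-1-yl]methyl benzoate | O=C(OC[C@]12O[C@H]1C=C[C@@H](O[Si](C)(C)C(C)(C)C)[C@H]2O)c1ccccc1
F3 | step 6 | [(1S,2R,3R,6S)-2-(benzoyloxy)-3-(tert-butyldimethylsilyloxy)-7-oxabicyclo[4.1.0]hept-4-en-1-yl]methyl benzoate | O=C(OC[C@]12O[C@H]1C=C[C@@H](O[Si](C)(C)C(C)(C)C)[C@H]2OC(=O)c1ccccc1)c1ccccc1
F4 | step 5 | (1R,2R,3R,6S)-1-(hydroxymethyl)-7-oxabicyclo[4.1.0]hept-4-ene-2,3-diol | OC[C@]12O[C@H]1C=C[C@@H](O)[C@H]2O
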